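The route rests on disconnecting the bond between the quaternary ring-B carbon C9 and the ring-fusion alkene carbon C10 (halimane numbering). A reductive 6-exo Heck cyclisation of a diosphenol triflate (C10–OTf on a ring-A enone, C1=O, C5=C10) onto a 1,1-disubstituted alkene (C9=C20H2) closes ring B, creates the C9 quaternary centre and turns the methylene carbon into the C20 methyl, with configuration relayed from the C8 methyl stereocentre. The feature exploited is the allylic quaternary C9 next to the C1=C10 alkene: the enone left by the cyclisation is then transposed reductively (C5–H, C1=C10). The precursor is a monocyclic cyclohexenone made by asymmetric Robinson-type annulation of an acyclic β-keto ester.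

Key step: step 13

Remarks
- Numbering (halimane): ring A = C1, C2, C3, C4, C5, C10; ring B = C5, C6, C7, C8, C9, C10; C18 = ester carbon and C19 = methyl on C4; C17 = methyl on C8; C20 = methyl on C9; side chain C11–C16 with the acetate on C15.
- The pseudoenantiomer of the cinchona catalyst in step 10 is chosen so that 16 is formed.
- Phosphine ligands on palladium are omitted from the SMILES of 19.

Step 1
Reactants: 1 (S)-citronellol
Product: 2 {[(3S)-3,7-dimethyloct-6-en-1-yl]oxy}triisopropylsilane
Conditions: TIPSCl, imidazole, DMF, rt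
Reagents that add atoms: chlorotriisopropylsilane, CC(C)[Si](Cl)(C(C)C)C(C)C
Why: Standard silylation of the primary alcohol leaves the chiral-pool stereocentre (future C13) untouched and installs an ether chosen to survive Lewis acid, fluoride at the enol silyl ether stage and dissolving metal.

Step 2
Reactants: 2 {[(3S)-3,7-dimethyloct-6-en-1-yl]oxy}triisopropylsilane
Product: 3 (4S)-4-methyl-6-[(triisopropylsilyl)oxy]hexanoic acid
Conditions: RuCl3·xH2O (2 mol %), NaIO4, CCl4/MeCN/H2O, rt
Reagents that add atoms: sodium periodate, [Na+].[O-]I(=O)(=O)=O; water, O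
Why: RuO4-mediated oxidative cleavage of the trisubstituted alkene (Sharpless conditions) should give the acid whose carboxyl carbon becomes C9, with loss of acetone and no effect on the remote stereocentre.

Step 3
Reactants: 3 (4S)-4-methyl-6-[(triisopropylsilyl)oxy]hexanoic acid; 4 (4R)-4-benzyl-3-propanoyl-1,3-oxazolidin-2-one
Product: 6 (4R)-4-benzyl-3-{(2S,6S)-2,6-dimethyl-3-oxo-8-[(triisopropylsilyl)oxy]octanoyl}-1,3-oxazolidin-2-one, via acid chloride 5 (not isolated)
Conditions: (COCl)2, cat. DMF, CH2Cl2, 0 °C to rt, concentrate; 4, LiN(i-Pr)2, THF, −78 °C, then 5, −78 °C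
Reagents that add atoms: none
Why: Evans acylation, in which the chelated Z-lithium enolate of the propionimide is acylated on the face opposite the benzyl group and so sets C8, the β-keto imide being protected from epimerisation by A(1,3) strain that keeps the C8–H bond out of alignment with the carbonyl groups.

Step 4
Reactants: 6 (4R)-4-benzyl-3-{(2S,6S)-2,6-dimethyl-3-oxo-8-[(triisopropylsilyl)oxy]octanoyl}-1,3-oxazolidin-2-one
Product: 7 (4R)-4-benzyl-3-{(2S,6S)-2,6-dimethyl-3-methylidene-8-[(triisopropylsilyl)oxy]octanoyl}-1,3-oxazolidin-2-one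
Conditions: Zn, CH2Br2, TiCl4, THF/CH2Cl2, 0 °C to rt
Reagents that add atoms: dibromomethane, BrCBr
Why: Takai–Lombardo methylenation, a non-basic methylene transfer suited to easily enolised ketones, should convert the ketone (much more reactive than the imide carbonyls) into the C9=C20 alkene without disturbing C8.

Step 5
Reactants: 7 (4R)-4-benzyl-3-{(2S,6S)-2,6-dimethyl-3-methylidene-8-[(triisopropylsilyl)oxy]octanoyl}-1,3-oxazolidin-2-one
Product: 8 (2S,6S)-2,6-dimethyl-3-methylidene-8-[(triisopropylsilyl)oxy]octan-1-ol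
Conditions: LiBH4, H2O (1 equiv), Et2O, 0 °C
Reagents that add atoms: none
Why: Reductive cleavage of the N-acyl oxazolidinone by LiBH4 should release the primary alcohol (C7) and the recoverable auxiliary without epimerising the allylic C8 centre.

Step 6
Reactants: 8 (2S,6S)-2,6-dimethyl-3-methylidene-8-[(triisopropylsilyl)oxy]octan-1-ol
Product: 9 {[(3S,7S)-8-iodo-3,7-dimethyl-6-methylideneoctyl]oxy}triisopropylsilane
Conditions: I2, PPh3, imidazole, CH2Cl2, 0 °C
Reagents that add atoms: iodine, II
Why: Appel-type iodination of the primary alcohol under neutral conditions leaves the alkene and the adjacent stereocentre unchanged.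

Step 7
Reactants: 9 {[(3S,7S)-8-iodo-3,7-dimethyl-6-methylideneoctyl]oxy}triisopropylsilane; 10 methyl 2-methyl-3-oxobutanoate
Product: 11 methyl (2RS,6R,10S)-2,6,10-trimethyl-7-methylidene-3-oxo-12-[(triisopropylsilyl)oxy]dodecanoate
Conditions: 10, NaH, THF, 0 °C; n-BuLi, 0 °C; then 9, 0 °C to rt
Reagents that add atoms: none
Why: Weiler dianion alkylation, in which the more basic terminal carbanion of the acetoacetate dianion displaces the primary iodide to form C6–C7, the C4 centre being left as an epimer mixture because it is set in step 10.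

Step 8
Reactants: 12 (tert-butyldimethylsilyloxy)acetaldehyde; 13 vinylmagnesium bromide
Product: 14 1-[(tert-butyldimethylsilyl)oxy]but-3-en-2-ol (racemic)
Conditions: CH2=CHMgBr, THF, −78 to 0 °C
Reagents that add atoms: none
Why: Grignard 1,2-addition to the aldehyde gives the allylic alcohol, whose stereocentre is removed in the next step.

Step 9
Reactants: 14 1-[(tert-butyldimethylsilyl)oxy]but-3-en-2-ol
Product: 15 1-[(tert-butyldimethylsilyl)oxy]but-3-en-2-one
Conditions: Dess–Martin periodinane, NaHCO3, CH2Cl2, 0 °C to rt, used at once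
Reagents that add atoms: none
Why: Dess–Martin oxidation under buffered, non-basic conditions should give the polymerisation-prone siloxymethyl vinyl ketone without conjugate addition or silyl loss.

Step 10
Reactants: 11 methyl (2RS,6R,10S)-2,6,10-trimethyl-7-methylidene-3-oxo-12-[(triisopropylsilyl)oxy]dodecanoate; 15 1-[(tert-butyldimethylsilyl)oxy]but-3-en-2-one
Product: 16 methyl (2S,6R,10S)-2-{4-[(tert-butyldimethylsilyl)oxy]-3-oxobutyl}-2,6,10-trimethyl-7-methylidene-3-oxo-12-[(triisopropylsilyl)oxy]dodecanoate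
Conditions: cupreine- or cupreidine-derived catalyst Q-PHN or QD-PHN (10 mol %; whichever pseudoenantiomer delivers the 2S adduct), CH2Cl2, −20 °C to rt
Reagents that add atoms: none
Why: Organocatalytic asymmetric Michael addition of an α-substituted β-keto ester to a vinyl ketone (bifunctional cinchona base and hydrogen-bond catalysis) creates the C4 quaternary centre under catalyst control, the C8 and C13 centres being remote and making any minor C4 epimer a separable diastereomer.

Step 11
Reactants: 16 methyl (2S,6R,10S)-2-{4-[(tert-butyldimethylsilyl)oxy]-3-oxobutyl}-2,6,10-trimethyl-7-methylidene-3-oxo-12-[(triisopropylsilyl)oxy]dodecanoate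
Product: 17 methyl (1S)-3-[(tert-butyldimethylsilyl)oxy]-2-{(3R,7S)-3,7-dimethyl-4-methylidene-9-[(triisopropylsilyl)oxy]nonyl}-1-methyl-4-oxocyclohex-2-ene-1-carboxylate
Conditions: pyrrolidine, AcOH, toluene, 50 °C
Reagents that add atoms: none
Why: Second stage of a Robinson annulation (amine-mediated intramolecular aldol condensation), in which the enamine formed at the oxygenated C10 methylene of the C1 ketone attacks the C5 ketone and dehydration gives the tetrasubstituted C5=C10 enone that already carries oxygen at C10, with no new stereocentre and a non-enolisable C4.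

Step 12
Reactants: 17 methyl (1S)-3-[(tert-butyldimethylsilyl)oxy]-2-{(3R,7S)-3,7-dimethyl-4-methylidene-9-[(triisopropylsilyl)oxy]nonyl}-1-methyl-4-oxocyclohex-2-ene-1-carboxylate
Product: 18 methyl (1S)-2-{(3R,7S)-3,7-dimethyl-4-methylidene-9-[(triisopropylsilyl)oxy]nonyl}-1-methyl-4-oxo-3-{[(trifluoromethyl)sulfonyl]oxy}cyclohex-2-ene-1-carboxylate
Conditions: CsF, PhNTf2, DME, rt
Reagents that add atoms: N-phenylbis(trifluoromethanesulfonimide), O=S(=O)(N(c1ccccc1)S(=O)(=O)C(F)(F)F)C(F)(F)F
Why: Fluoride cleaves the enol silyl ether (far more labile than the alkyl triisopropylsilyl ether) to the diosphenolate, which is O-sulfonylated to the alkenyl triflate at C10 (enolate trapping as triflate).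

Step 13
Reactants: 18 methyl (1S)-2-{(3R,7S)-3,7-dimethyl-4-methylidene-9-[(triisopropylsilyl)oxy]nonyl}-1-methyl-4-oxo-3-{[(trifluoromethyl)sulfonyl]oxy}cyclohex-2-ene-1-carboxylate
Product: 20 methyl (1S,5S,6R)-1,5,6-trimethyl-5-{(3S)-3-methyl-5-[(triisopropylsilyl)oxy]pentyl}-4-oxo-1,2,3,4,5,6,7,8-octahydronaphthalene-1-carboxylate, via alkylpalladium triflate 19 (not isolated)
Conditions: Pd(OAc)2 (10 mol %), PPh3 (20 mol %), HCO2Na (added in portions), DMF, 80 °C
Reagents that add atoms: none
Why: Oxidative addition of zerovalent palladium into the C10–OTf bond gives a cationic alkenylpalladium species that inserts the tethered C9=C20 alkene in a syn 6-exo-trig carbopalladation (ring B: C5, C6, C7, C8, C9, C10), forming the C9–C10 bond and leaving a neopentyl-type alkylpalladium at C20 that has no β-hydrogen and is therefore intercepted by formate (decarboxylation to a palladium hydride, then C–H reductive elimination) to give the C20 methyl. The closest known reaction type is the hydride-terminated (reductive) intramolecular Heck cyclisation of alkenyl and aryl halides or triflates onto 1,1-disubstituted alkenes to make quaternary centres. The new stereocentre C9 is controlled by the adjacent C8 methyl: in the chair-like transition state with eclipsed Pd–C10 and C9=C20 bonds the C8 methyl lies pseudo-equatorial (its allylic hydrogen, not the methyl, sits next to the in-plane C11 methylene, which avoids A(1,2) strain), the palladium-bound CH2 becomes the pseudo-axial C9 substituent and so ends cis to the C8 methyl. The step needs exo rather than 7-endo insertion, which the short tether and the cis-fixed geometry of the ring-A alkenylpalladium should secure, and it needs cyclisation to outrun direct formate reduction of the alkenylpalladium, which the cationic triflate pathway and portionwise formate addition should favour. The distant C4 centre is not expected to influence the facial choice.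

Step 14
Reactants: 20 methyl (1S,5S,6R)-1,5,6-trimethyl-5-{(3S)-3-methyl-5-[(triisopropylsilyl)oxy]pentyl}-4-oxo-1,2,3,4,5,6,7,8-octahydronaphthalene-1-carboxylate
Product: 22 methyl (1S,5S,6R,8aR)-1,5,6-trimethyl-5-{(3S)-3-methyl-5-[(triisopropylsilyl)oxy]pentyl}-4-{[(trifluoromethyl)sulfonyl]oxy}-1,2,3,5,6,7,8,8a-octahydronaphthalene-1-carboxylate, via lithium enolate 21 (not isolated)
Conditions: Li (2.2 equiv), NH3/THF, t-BuOH (1 equiv), −78 °C; isoprene; evaporate NH3; PhNTf2, THF, 0 °C to rt
Reagents that add atoms: N-phenylbis(trifluoromethanesulfonimide), O=S(=O)(N(c1ccccc1)S(=O)(=O)C(F)(F)F)C(F)(F)F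
Why: Dissolving-metal enone reduction with regiospecific enolate trapping, in which C5 is protonated axially with respect to ring A to give the more stable of the two possible isomers (H5 cis to the axial C9 methyl, ring B a chair with the C8 methyl and the C11 chain equatorial) and the C1–C10 enolate is O-triflated so that the double bond is fixed at C1=C10.

Step 15
Reactants: 22 methyl (1S,5S,6R,8aR)-1,5,6-trimethyl-5-{(3S)-3-methyl-5-[(triisopropylsilyl)oxy]pentyl}-4-{[(trifluoromethyl)sulfonyl]oxy}-1,2,3,5,6,7,8,8a-octahydronaphthalene-1-carboxylate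
Product: 23 methyl (1S,5S,6R,8aR)-1,5,6-trimethyl-5-{(3S)-3-methyl-5-[(triisopropylsilyl)oxy]pentyl}-1,2,3,5,6,7,8,8a-octahydronaphthalene-1-carboxylate
Conditions: Pd(OAc)2 (5 mol %), PPh3 (10 mol %), Bu3N, HCO2H, DMF, 60 °C
Reagents that add atoms: none
Why: Palladium-catalysed formate reduction of the alkenyl triflate replaces the triflate by hydrogen with the double bond held at C1=C10 and no stereocentre affected.

Step 16
Reactants: 23 methyl (1S,5S,6R,8aR)-1,5,6-trimethyl-5-{(3S)-3-methyl-5-[(triisopropylsilyl)oxy]pentyl}-1,2,3,5,6,7,8,8a-octahydronaphthalene-1-carboxylate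
Product: 25 methyl (1S,5S,6R,8aR)-5-[(3S)-5-acetoxy-3-methylpentyl]-1,5,6-trimethyl-1,2,3,5,6,7,8,8a-octahydronaphthalene-1-carboxylate, via primary alcohol 24 (not isolated)
Conditions: Bu4NF, THF, rt; then Ac2O, pyridine, DMAP, rt
Reagents that add atoms: acetic anhydride, CC(=O)OC(C)=O
Why: Fluoride desilylation followed by acetylation in the same flask (DMAP-catalysed acyl transfer) converts the silyl ether into the primary acetate and should give the target.

Compound list
1 | (S)-citronellol, (3S)-3,7-dimethyloct-6-en-1-ol | CC(C)=CCC[C@H](C)CCO | starting material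
2 | {[(3S)-3,7-dimethyloct-6-en-1-yl]oxy}triisopropylsilane | CC(C)=CCC[C@H](C)CCO[Si](C(C)C)(C(C)C)C(C)C | intermediate
3 | (4S)-4-methyl-6-[(triisopropylsilyl)oxy]hexanoic acid | OC(=O)CC[C@H](C)CCO[Si](C(C)C)(C(C)C)C(C)C | intermediate
4 | (4R)-4-benzyl-3-propanoyl-1,3-oxazolidin-2-one | CCC(=O)N1[C@H](Cc2ccccc2)COC1=O | starting material
5 | (4S)-4-methyl-6-[(triisopropylsilyl)oxy]hexanoyl chloride | ClC(=O)CC[C@H](C)CCO[Si](C(C)C)(C(C)C)C(C)C | intermediate (not isolated)
6 | (4R)-4-benzyl-3-{(2S,6S)-2,6-dimethyl-3-oxo-8-[(triisopropylsilyl)oxy]octanoyl}-1,3-oxazolidin-2-one | O=C1OC[C@@H](Cc2ccccc2)N1C(=O)[C@@H](C)C(=O)CC[C@H](C)CCO[Si](C(C)C)(C(C)C)C(C)C | intermediate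
7 | (4R)-4-benzyl-3-{(2S,6S)-2,6-dimethyl-3-methylidene-8-[(triisopropylsilyl)oxy]octanoyl}-1,3-oxazolidin-2-one | O=C1OC[C@@H](Cc2ccccc2)N1C(=O)[C@@H](C)C(=C)CC[C@H](C)CCO[Si](C(C)C)(C(C)C)C(C)C | intermediate
8 | (2S,6S)-2,6-dimethyl-3-methylidene-8-[(triisopropylsilyl)oxy]octan-1-ol | OC[C@@H](C)C(=C)CC[C@H](C)CCO[Si](C(C)C)(C(C)C)C(C)C | intermediate
9 | {[(3S,7S)-8-iodo-3,7-dimethyl-6-methylideneoctyl]oxy}triisopropylsilane | IC[C@@H](C)C(=C)CC[C@H](C)CCO[Si](C(C)C)(C(C)C)C(C)C | intermediate
10 | methyl 2-methyl-3-oxobutanoate | COC(=O)C(C)C(C)=O | starting material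
11 | methyl (2RS,6R,10S)-2,6,10-trimethyl-7-methylidene-3-oxo-12-[(triisopropylsilyl)oxy]dodecanoate | COC(=O)C(C)C(=O)CC[C@@H](C)C(=C)CC[C@H](C)CCO[Si](C(C)C)(C(C)C)C(C)C | intermediate
12 | (tert-butyldimethylsilyloxy)acetaldehyde | CC(C)(C)[Si](C)(C)OCC=O | starting material
13 | vinylmagnesium bromide | C=C[Mg]Br | starting material
14 | 1-[(tert-butyldimethylsilyl)oxy]but-3-en-2-ol (racemic) | C=CC(O)CO[Si](C)(C)C(C)(C)C | intermediate
15 | 1-[(tert-butyldimethylsilyl)oxy]but-3-en-2-one | C=CC(=O)CO[Si](C)(C)C(C)(C)C | intermediate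
16 | methyl (2S,6R,10S)-2-{4-[(tert-butyldimethylsilyl)oxy]-3-oxobutyl}-2,6,10-trimethyl-7-methylidene-3-oxo-12-[(triisopropylsilyl)oxy]dodecanoate | COC(=O)[C@@](C)(CCC(=O)CO[Si](C)(C)C(C)(C)C)C(=O)CC[C@@H](C)C(=C)CC[C@H](C)CCO[Si](C(C)C)(C(C)C)C(C)C | intermediate
17 | methyl (1S)-3-[(tert-butyldimethylsilyl)oxy]-2-{(3R,7S)-3,7-dimethyl-4-methylidene-9-[(triisopropylsilyl)oxy]nonyl}-1-methyl-4-oxocyclohex-2-ene-1-carboxylate | COC(=O)[C@@]1(C)CCC(=O)C(O[Si](C)(C)C(C)(C)C)=C1CC[C@@H](C)C(=C)CC[C@H](C)CCO[Si](C(C)C)(C(C)C)C(C)C | intermediate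
18 | methyl (1S)-2-{(3R,7S)-3,7-dimethyl-4-methylidene-9-[(triisopropylsilyl)oxy]nonyl}-1-methyl-4-oxo-3-{[(trifluoromethyl)sulfonyl]oxy}cyclohex-2-ene-1-carboxylate | COC(=O)[C@@]1(C)CCC(=O)C(OS(=O)(=O)C(F)(F)F)=C1CC[C@@H](C)C(=C)CC[C@H](C)CCO[Si](C(C)C)(C(C)C)C(C)C | intermediate
19 | C20 alkylpalladium triflate formed by 6-exo insertion (phosphines omitted) | COC(=O)[C@@]1(C)CCC(=O)C2=C1CC[C@@H](C)[C@]2(C[Pd]OS(=O)(=O)C(F)(F)F)CC[C@H](C)CCO[Si](C(C)C)(C(C)C)C(C)C | intermediate (not isolated)
20 | methyl (1S,5S,6R)-1,5,6-trimethyl-5-{(3S)-3-methyl-5-[(triisopropylsilyl)oxy]pentyl}-4-oxo-1,2,3,4,5,6,7,8-octahydronaphthalene-1-carboxylate | COC(=O)[C@@]1(C)CCC(=O)C2=C1CC[C@@H](C)[C@]2(C)CC[C@H](C)CCO[Si](C(C)C)(C(C)C)C(C)C | intermediate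
21 | lithium C1–C10 enolate of the C5-reduced ketone | COC(=O)[C@@]1(C)CCC(O[Li])=C2[C@H]1CC[C@@H](C)[C@]2(C)CC[C@H](C)CCO[Si](C(C)C)(C(C)C)C(C)C | intermediate (not isolated)
22 | methyl (1S,5S,6R,8aR)-1,5,6-trimethyl-5-{(3S)-3-methyl-5-[(triisopropylsilyl)oxy]pentyl}-4-{[(trifluoromethyl)sulfonyl]oxy}-1,2,3,5,6,7,8,8a-octahydronaphthalene-1-carboxylate | COC(=O)[C@@]1(C)CCC(OS(=O)(=O)C(F)(F)F)=C2[C@H]1CC[C@@H](C)[C@]2(C)CC[C@H](C)CCO[Si](C(C)C)(C(C)C)C(C)C | intermediate
23 | methyl (1S,5S,6R,8aR)-1,5,6-trimethyl-5-{(3S)-3-methyl-5-[(triisopropylsilyl)oxy]pentyl}-1,2,3,5,6,7,8,8a-octahydronaphthalene-1-carboxylate | COC(=O)[C@@]1(C)CCC=C2[C@H]1CC[C@@H](C)[C@]2(C)CC[C@H](C)CCO[Si](C(C)C)(C(C)C)C(C)C | intermediate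
24 | methyl (1S,5S,6R,8aR)-5-[(3S)-5-hydroxy-3-methylpentyl]-1,5,6-trimethyl-1,2,3,5,6,7,8,8a-octahydronaphthalene-1-carboxylate | COC(=O)[C@@]1(C)CCC=C2[C@H]1CC[C@@H](C)[C@]2(C)CC[C@H](C)CCO | intermediate (not isolated)
25 | methyl (1S,5S,6R,8aR)-5-[(3S)-5-acetoxy-3-methylpentyl]-1,5,6-trimethyl-1,2,3,5,6,7,8,8a-octahydronaphthalene-1-carboxylate | COC(=O)[C@@]1(C)CCC=C2[C@H]1CC[C@@H](C)[C@]2(C)CC[C@H](C)CCOC(C)=O | target

Total step count: 16. Longest linear sequence: 14 steps (steps 1–7 and 10–16; steps 8–9 make the Michael acceptor).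

Steps most likely to fail

Step 13. What may go wrong: formate may deliver hydride to the alkenylpalladium before carbopalladation (simple detriflation), or the β-hydrogen-free neopentylpalladium may drift by 3-exo insertion into the C5=C10 bond before it is reduced. The fallback sets out from 18 and returns at 20. The ring closure would be run with no hydride present, as a palladium-catalysed iodine-atom-transfer carbopalladation (carboiodination, known for alkenyl and aryl halides onto 1,1-disubstituted alkenes): Pd(OAc)2, dppf, Bu4NI, toluene, 100 °C. Triflate–iodide exchange at palladium, 6-exo insertion and C–I reductive elimination should give the neopentyl iodide F1. A separate radical deiodination (Bu3SnH, AIBN, benzene, 80 °C, high tin hydride concentration) would then give 20.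

Step 11. What may go wrong: enamine aldol closure onto the neopentyl C5 ketone may be slow, so that retro-Michael fragmentation or loss or migration of the silyloxy group at C10 competes. The fallback sets out from 11 and returns at 18. 11 would be added to but-3-en-2-one under the conditions of step 10 to give the diketone F2, which is closed by the classical pyrrolidine/AcOH Robinson condensation to the enone F3. Nucleophilic epoxidation of the enone only (H2O2, NaOH, MeOH, 0 °C; the isolated alkene is inert) would give the epoxy ketone F4. Base-mediated isomerisation (KOt-Bu, t-BuOH/THF; deprotonation at C10 and β-opening of the epoxide) would give the diosphenol F5, and Tf2O/pyridine (CH2Cl2, −78 °C) would convert it into 18.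

Step 14. What may go wrong: solvated electrons may over-reduce the methyl ester, or C5 may be protonated from the wrong face. The fallback sets out from 20 and returns at 23, bypassing 22. 20 would be condensed with TsNHNH2 (EtOH, cat. AcOH, reflux) to the tosylhydrazone F6. Reduction with catecholborane (CHCl3, 0 °C) and heating with NaOAc·3H2O would expel sulfinate and then dinitrogen from the allylic diazene, with suprafacial hydrogen transfer to C5 and shift of the double bond to C1=C10 (reductive 1,3-transposition of an enone tosylhydrazone). Hydride is expected to add to C1 anti to the pseudo-axial C9 methyl, so that hydrogen reaches C5 on the methyl face.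

Further compounds
F1 | step 13 | neopentyl iodide: 20 with CH2I in place of the C9 methyl (C20 iodide, other centres as in 20) | COC(=O)[C@@]1(C)CCC(=O)C2=C1CC[C@@H](C)[C@]2(CI)CC[C@H](C)CCO[Si](C(C)C)(C(C)C)C(C)C
F2 | step 11 | methyl (2S,6R,10S)-2,6,10-trimethyl-7-methylidene-3-oxo-2-(3-oxobutyl)-12-[(triisopropylsilyl)oxy]dodecanoate | COC(=O)[C@@](C)(CCC(C)=O)C(=O)CC[C@@H](C)C(=C)CC[C@H](C)CCO[Si](C(C)C)(C(C)C)C(C)C
F3 | step 11 | methyl (1S)-2-{(3R,7S)-3,7-dimethyl-4-methylidene-9-[(triisopropylsilyl)oxy]nonyl}-1-methyl-4-oxocyclohex-2-ene-1-carboxylate | COC(=O)[C@@]1(C)CCC(=O)C=C1CC[C@@H](C)C(=C)CC[C@H](C)CCO[Si](C(C)C)(C(C)C)C(C)C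
F4 | step 11 | 2,3-epoxide of F3 (α,β-epoxy ketone, epoxide configuration immaterial) | COC(=O)[C@@]1(C)CCC(=O)C2OC21CC[C@@H](C)C(=C)CC[C@H](C)CCO[Si](C(C)C)(C(C)C)C(C)C
F5 | step 11 | methyl (1S)-2-{(3R,7S)-3,7-dimethyl-4-methylidene-9-[(triisopropylsilyl)oxy]nonyl}-3-hydroxy-1-methyl-4-oxocyclohex-2-ene-1-carboxylate (diosphenol) | COC(=O)[C@@]1(C)CCC(=O)C(O)=C1CC[C@@H](C)C(=C)CC[C@H](C)CCO[Si](C(C)C)(C(C)C)C(C)C
F6 | step 14 | 4-(4-methylbenzenesulfonyl)hydrazone of 20 | COC(=O)[C@@]1(C)CCC(=NNS(=O)(=O)c3ccc(C)cc3)C2=C1CC[C@@H](C)[C@]2(C)CC[C@H](C)CCO[Si](C(C)C)(C(C)C)C(C)C
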